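Everything rests on cutting the two benzylic C–C bonds, C7–C8 and C8'–C7', of the 3,7-dioxabicyclo[3.3.0]octane core, which leaves C9–C8–C8'–C9' as a butenolide (C9' carbonyl, C9 menthyl acetal). The feature used is the ring-fusion bond C8–C8': its substituents C7 and C7' sit trans on that γ-lactone. In one operation a lithiated guaiacyl dithiane adds to C8 and the resulting enolate captures the dihydrobenzofuran aldehyde at C8', so both fusion centres follow from the acetal carbon. The precursors are (5S)-5-menthyloxyfuran-2(5H)-one, a silylated aryl dithiane and a silylated cis-2-aryl-3-(hydroxymethyl)dihydrobenzofuran-5-carbaldehyde; both aryl groups are later turned endo by hydride.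

Key step: step 14

Assumption (chemistry): in the dirhodium-carbene C–H insertion of step 10 the S-configured N-phthaloyl-tert-leucinate catalyst is taken to favour the (2R,3S) cis ester, so its R-configured antipode is specified to reach the (2S,3R) ester. If the sense proves opposite, the other catalyst antipode is used with no other change.

Remarks on the design:
- The target has the dihydrobenzofuran 2,3-cis (2S,3S) and both aryl groups endo on the bicycle (7S,8S,7'S,8'S; all four ring hydrogens on the convex face).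
- All three silyl groups are triisopropylsilyl, which resists amidine base, organolithium and LiAlH4 better than an aryl tert-butyldimethylsilyl ether and allows one fluoride step at the end.
- The dihydrobenzofuran aldehyde is built from 5-bromovanillin, which already carries the formyl group para to the phenol, so no one-carbon homologation is needed.

Abbreviations in names:
- TIPS = triisopropylsilyl.
- Ar = 3-methoxy-4-(triisopropylsilyloxy)phenyl.
- ArB = (2S,3S)-7-methoxy-2-[3-methoxy-4-(triisopropylsilyloxy)phenyl]-3-[(triisopropylsilyloxy)methyl]-2,3-dihydrobenzofuran-5-yl (2,3-cis).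
- menthyl = (1S,2R,5S)-2-isopropyl-5-methylcyclohexyl.
- Lignan locants: C7/C8/C9 on the guaiacyl side, C7'/C8'/C9' on the dihydrobenzofuran side.

Step 1
Reactants: 1 furfural (furan-2-carbaldehyde)
Product: 2 (±)-5-hydroxyfuran-2(5H)-one
Conditions: O2, visible light, rose bengal (cat.), MeOH, rt
Reagents that add atoms: dioxygen, O=O
Why: Schenck-type dye-sensitised photooxygenation, in which singlet oxygen adds across the furan diene and methanol removes the formyl carbon as methyl formate; the hemiacetal carbon forms racemic and is settled in step 2.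

Step 2
Reactants: 2 (±)-5-hydroxyfuran-2(5H)-one; 3 (+)-menthol, (1S,2R,5S)-2-isopropyl-5-methylcyclohexan-1-ol
Product: 4 (5S)-5-[(1S,2R,5S)-menthyloxy]furan-2(5H)-one
Conditions: camphorsulfonic acid (cat.), benzene, reflux (Dean–Stark); crystallisation from petroleum ether, mother liquor re-equilibrated with acid and recrystallised
Reagents that add atoms: none
Why: Acid-catalysed acetal formation (Fischer-type glycosidation of the lactol) should give both C5 epimers, and the acetal stereocentre is fixed as 5S because that epimer crystallises while acid equilibrates the one left in solution.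

Step 3
Reactants: 5 vanillin (4-hydroxy-3-methoxybenzaldehyde)
Product: 6 3-methoxy-4-(triisopropylsilyloxy)benzaldehyde
Conditions: TIPSCl, imidazole, DMF, rt
Reagents that add atoms: triisopropylsilyl chloride, CC(C)[Si](Cl)(C(C)C)C(C)C
Why: Silyl ether formation at the phenol with imidazole as base; the bulky silyl group is chosen to survive the later organolithium, hydride and base steps.

Step 4
Reactants: 6 3-methoxy-4-(triisopropylsilyloxy)benzaldehyde
Product: 7 2-[3-methoxy-4-(triisopropylsilyloxy)phenyl]-1,3-dithiane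
Conditions: HS(CH2)3SH, BF3·OEt2 (cat.), CH2Cl2, 0 °C
Reagents that add atoms: propane-1,3-dithiol, SCCCS
Why: Lewis-acid-catalysed dithioacetalisation of an aromatic aldehyde, which the aryl silyl ether should tolerate at low temperature.

Step 5
Reactants: 6 3-methoxy-4-(triisopropylsilyloxy)benzaldehyde
Product: 8 [3-methoxy-4-(triisopropylsilyloxy)phenyl]methanol
Conditions: NaBH4, MeOH/THF, 0 °C
Reagents that add atoms: none
Why: Borohydride reduction of the aldehyde to the primary benzylic alcohol, with no other reducible group present.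

Step 6
Reactants: 8 [3-methoxy-4-(triisopropylsilyloxy)phenyl]methanol; 9 5-bromovanillin (3-bromo-4-hydroxy-5-methoxybenzaldehyde)
Product: 10 3-bromo-5-methoxy-4-{[3-methoxy-4-(triisopropylsilyloxy)benzyl]oxy}benzaldehyde
Conditions: PPh3, diisopropyl azodicarboxylate, THF, 0 °C → rt
Reagents that add atoms: none
Why: Mitsunobu etherification, in which the phenol (acidified by the para formyl and ortho bromo groups) is alkylated by the primary benzylic alcohol under neutral conditions that spare the aryl silyl ether and avoid a labile electron-rich benzyl halide.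

Step 7
Reactants: 10 3-bromo-5-methoxy-4-{[3-methoxy-4-(triisopropylsilyloxy)benzyl]oxy}benzaldehyde
Product: 11 2-(3-bromo-5-methoxy-4-{[3-methoxy-4-(triisopropylsilyloxy)benzyl]oxy}phenyl)-1,3-dioxolane
Conditions: HOCH2CH2OH, pyridinium p-toluenesulfonate (cat.), benzene, reflux (Dean–Stark)
Reagents that add atoms: ethane-1,2-diol, OCCO
Why: Acid-catalysed acetalisation with azeotropic removal of water masks the aldehyde, which the zinc enolate of step 8 would otherwise attack.

Step 8
Reactants: 11 2-(3-bromo-5-methoxy-4-{[3-methoxy-4-(triisopropylsilyloxy)benzyl]oxy}phenyl)-1,3-dioxolane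
Product: 12 methyl 2-[5-(1,3-dioxolan-2-yl)-3-methoxy-2-{[3-methoxy-4-(triisopropylsilyloxy)benzyl]oxy}phenyl]acetate
Conditions: BrZnCH2CO2Me (from BrCH2CO2Me and Zn in THF), Pd2(dba)3 (cat.), XPhos (cat.), THF, 60 °C
Reagents that add atoms: bromo(2-methoxy-2-oxoethyl)zinc, COC(=O)C[Zn]Br
Why: Negishi-type cross-coupling of the aryl bromide with a Reformatsky zinc enolate (ester α-arylation under neutral conditions), which should tolerate the acetal, the benzyl ether and the silyl ether.

Step 9
Reactants: 12 methyl 2-[5-(1,3-dioxolan-2-yl)-3-methoxy-2-{[3-methoxy-4-(triisopropylsilyloxy)benzyl]oxy}phenyl]acetate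
Product: 13 methyl 2-diazo-2-[5-(1,3-dioxolan-2-yl)-3-methoxy-2-{[3-methoxy-4-(triisopropylsilyloxy)benzyl]oxy}phenyl]acetate
Conditions: 4-acetamidobenzenesulfonyl azide, DBU, dry MeCN, 0 °C → rt
Reagents that add atoms: 4-acetamidobenzenesulfonyl azide, CC(=O)Nc1ccc(cc1)S(=O)(=O)N=[N+]=[N-]
Why: Regitz diazo transfer to the aryl- and ester-activated methylene gives the aryldiazoacetate; dry conditions keep the aryl silyl ether intact.

Step 10
Reactants: 13 methyl 2-diazo-2-[5-(1,3-dioxolan-2-yl)-3-methoxy-2-{[3-methoxy-4-(triisopropylsilyloxy)benzyl]oxy}phenyl]acetate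
Product: 14 methyl (2S,3R)-5-(1,3-dioxolan-2-yl)-7-methoxy-2-[3-methoxy-4-(triisopropylsilyloxy)phenyl]-2,3-dihydrobenzofuran-3-carboxylate (2,3-cis)
Conditions: Rh2(R-PTTL)4 (1 mol %; PTTL = N-phthaloyl-tert-leucinate), toluene, −60 °C
Reagents that add atoms: none
Why: Intramolecular dirhodium-carbene 1,5 C–H insertion into the benzylic ether C–H bond, which the ether oxygen and the electron-rich arene activate; the concerted insertion should place aryl and ester cis, and the chiral carboxylate ligands select the carbene face so that C2 and C3 are set together as 2S,3R.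

Step 11
Reactants: 14 methyl (2S,3R)-5-(1,3-dioxolan-2-yl)-7-methoxy-2-[3-methoxy-4-(triisopropylsilyloxy)phenyl]-2,3-dihydrobenzofuran-3-carboxylate
Product: 15 {(2S,3S)-5-(1,3-dioxolan-2-yl)-7-methoxy-2-[3-methoxy-4-(triisopropylsilyloxy)phenyl]-2,3-dihydrobenzofuran-3-yl}methanol (2,3-cis)
Conditions: LiAlH4, THF, −78 → 0 °C
Reagents that add atoms: none
Why: Hydride reduction of the ester to the primary alcohol at low temperature; the cis relationship should be kept because the transient aldehyde is reduced faster than it can enolise (the C3 descriptor changes only through priority).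

Step 12
Reactants: 15 {(2S,3S)-5-(1,3-dioxolan-2-yl)-7-methoxy-2-[3-methoxy-4-(triisopropylsilyloxy)phenyl]-2,3-dihydrobenzofuran-3-yl}methanol
Product: 16 2-{(2S,3S)-7-methoxy-2-[3-methoxy-4-(triisopropylsilyloxy)phenyl]-3-[(triisopropylsilyloxy)methyl]-2,3-dihydrobenzofuran-5-yl}-1,3-dioxolane (2,3-cis)
Conditions: TIPSCl, imidazole, DMF, rt
Reagents that add atoms: triisopropylsilyl chloride, CC(C)[Si](Cl)(C(C)C)C(C)C
Why: Silyl ether formation at the unhindered primary alcohol removes the only acidic hydrogen that could quench the enolate of the key step.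

Step 13
Reactants: 16 2-{(2S,3S)-7-methoxy-2-[3-methoxy-4-(triisopropylsilyloxy)phenyl]-3-[(triisopropylsilyloxy)methyl]-2,3-dihydrobenzofuran-5-yl}-1,3-dioxolane
Product: 17 (2S,3S)-7-methoxy-2-[3-methoxy-4-(triisopropylsilyloxy)phenyl]-3-[(triisopropylsilyloxy)methyl]-2,3-dihydrobenzofuran-5-carbaldehyde (2,3-cis; ArB–CHO)
Conditions: pyridinium p-toluenesulfonate (cat.), acetone/H2O, 50 °C
Reagents that add atoms: water, O
Why: Mild acid-catalysed acetal hydrolysis, easy here because the para ring oxygen stabilises the oxocarbenium ion, under conditions that should leave the silyl ethers and the benzylic ring ether intact.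

Step 14
Reactants: 7 2-[3-methoxy-4-(triisopropylsilyloxy)phenyl]-1,3-dithiane; 4 (5S)-5-[(1S,2R,5S)-menthyloxy]furan-2(5H)-one; 17 (2S,3S)-7-methoxy-2-[3-methoxy-4-(triisopropylsilyloxy)phenyl]-3-[(triisopropylsilyloxy)methyl]-2,3-dihydrobenzofuran-5-carbaldehyde
Product: 20 (3R,4S,5S)-3-[(S)-hydroxy(ArB)methyl]-4-(2-Ar-1,3-dithian-2-yl)-5-[(1S,2R,5S)-menthyloxy]dihydrofuran-2(3H)-one (trans,trans lactone; carbinol epimer drawn is one of two possible), via lithiated dithiane 18 (not isolated), via lithium lactone enolate 19 (not isolated)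
Conditions: n-BuLi, THF, −78 → −20 °C; then 4, −78 °C; then 17, −78 °C; aq. NH4Cl
Reagents that add atoms: none
Why: Deprotonation of 7 gives the sulfur-stabilised carbanion 18, which adds in a conjugate sense to C4 of butenolide 4 (C7–C8 bond) to give lithium enolate 19, and 19 is trapped at C3 by aldehyde 17 in an aldol addition (C8'–C7' bond). The closest known reaction type is the tandem Michael addition–aldol reaction of lithiated 2-aryl-1,3-dithianes with 5-alkoxyfuran-2(5H)-ones. No ring is closed. C8 is set by the acetal carbon C9, whose menthyloxy group shields one face of the flat butenolide so that 18 enters anti to it; C8' is set by the bulky dithianyl group now on C8, anti to which the aldehyde approaches; the carbinol centre C7' is not controlled and is erased in step 16. The step needs 1,4- over 1,2-addition, which the soft dithiane anion and the unhindered β-carbon should secure, and capture of 19 at −78 °C before proton exchange, which is supported by 17 carrying no acidic hydrogen (both hydroxyls silylated).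

Step 15
Reactants: 20 (3R,4S,5S)-3-[(S)-hydroxy(ArB)methyl]-4-(2-Ar-1,3-dithian-2-yl)-5-[(1S,2R,5S)-menthyloxy]dihydrofuran-2(3H)-one
Product: 21 (2S,3S)-2-(2-Ar-1,3-dithian-2-yl)-3-[(S)-hydroxy(ArB)methyl]butane-1,4-diol
Conditions: LiAlH4, THF, 0 °C → rt
Reagents that add atoms: none
Why: LiAlH4 reduction of the lactone, in which ring opening unmasks the acetal carbon as an aldehyde with loss of menthol and this is reduced in turn, so that C9 and C9' both become hydroxymethyl groups while C8 and C8' are untouched.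

Step 16
Reactants: 21 (2S,3S)-2-(2-Ar-1,3-dithian-2-yl)-3-[(S)-hydroxy(ArB)methyl]butane-1,4-diol
Product: 22 (2S,3S)-3-(2-Ar-1,3-dithian-2-yl)-4-hydroxy-2-(hydroxymethyl)-1-ArB-butan-1-one
Conditions: MnO2 (excess), CH2Cl2, rt
Reagents that add atoms: none
Why: Chemoselective MnO2 oxidation of the benzylic secondary alcohol to the aryl ketone removes the uncontrolled carbinol centre and should leave the two primary aliphatic alcohols and the dithiane unchanged.

Step 17
Reactants: 22 (2S,3S)-3-(2-Ar-1,3-dithian-2-yl)-4-hydroxy-2-(hydroxymethyl)-1-ArB-butan-1-one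
Product: 23 (2S,3S)-2,3-bis(hydroxymethyl)-1-Ar-4-ArB-butane-1,4-dione
Conditions: PhI(O2CCF3)2, NaHCO3, MeCN/H2O (9:1), 0 °C
Reagents that add atoms: water, O
Why: Oxidative dethioacetalisation with a hypervalent iodine reagent in buffered aqueous acetonitrile, where sulfur should be oxidised much faster than the silylated arenes and water delivers the carbonyl oxygen.

Step 18
Reactants: 23 (2S,3S)-2,3-bis(hydroxymethyl)-1-Ar-4-ArB-butane-1,4-dione
Product: 24 (7S,8S,7'S,8'S)-2-Ar-6-ArB-3,7-dioxabicyclo[3.3.0]octane (both aryl groups endo; tris-TIPS ether of the target)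
Conditions: Et3SiH (excess), BF3·OEt2, CH2Cl2, −78 → −40 °C; cold aq. NaHCO3
Reagents that add atoms: none
Why: Lewis-acid-promoted reductive cyclisation (ionic hydrogenation) of each γ-hydroxy ketone through a cyclic aryl-stabilised oxocarbenium ion; hydride from Et3SiH should enter anti to the C8/C8' substituents, that is from the convex face of the cis-fused bicycle, so that the new hydrogens at C7 and C7' are cis to the ring-fusion hydrogens and both aryl groups end endo.

Step 19
Reactants: 24 (7S,8S,7'S,8'S)-2-Ar-6-ArB-3,7-dioxabicyclo[3.3.0]octane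
Product: 25 target CNP0303197.1, (7S,8S,7'S,8'S)-2-(4-hydroxy-3-methoxyphenyl)-6-[(2S,3S)-2-(4-hydroxy-3-methoxyphenyl)-3-(hydroxymethyl)-7-methoxy-2,3-dihydrobenzofuran-5-yl]-3,7-dioxabicyclo[3.3.0]octane
Conditions: Bu4NF, AcOH, THF, 0 °C → rt
Reagents that add atoms: none
Why: Fluoride-induced cleavage of the two aryl and one alkyl silyl ethers, buffered with acetic acid so that no phenoxide can open the benzylic ethers; no stereocentre is touched.

Compound list
1 | furfural | O=Cc1ccco1 | starting material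
2 | (±)-5-hydroxyfuran-2(5H)-one | OC1OC(=O)C=C1 | intermediate
3 | (+)-menthol, (1S,2R,5S) | C[C@H]1CC[C@@H]([C@H](C1)O)C(C)C | starting material
4 | (5S)-5-[(1S,2R,5S)-menthyloxy]furan-2(5H)-one | C[C@H]1CC[C@@H]([C@H](C1)O[C@H]1OC(=O)C=C1)C(C)C | intermediate
5 | vanillin | COc1cc(C=O)ccc1O | starting material
6 | 3-methoxy-4-(triisopropylsilyloxy)benzaldehyde | COc1cc(C=O)ccc1O[Si](C(C)C)(C(C)C)C(C)C | intermediate
7 | 2-[3-methoxy-4-(triisopropylsilyloxy)phenyl]-1,3-dithiane | COc1cc(C2SCCCS2)ccc1O[Si](C(C)C)(C(C)C)C(C)C | intermediate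
8 | [3-methoxy-4-(triisopropylsilyloxy)phenyl]methanol | COc1cc(CO)ccc1O[Si](C(C)C)(C(C)C)C(C)C | intermediate
9 | 5-bromovanillin | COc1cc(C=O)cc(Br)c1O | starting material
10 | 3-bromo-5-methoxy-4-{[3-methoxy-4-(triisopropylsilyloxy)benzyl]oxy}benzaldehyde | COc1cc(C=O)cc(Br)c1OCc1ccc(O[Si](C(C)C)(C(C)C)C(C)C)c(OC)c1 | intermediate
11 | 1,3-dioxolane of 10 | COc1cc(C2OCCO2)cc(Br)c1OCc1ccc(O[Si](C(C)C)(C(C)C)C(C)C)c(OC)c1 | intermediate
12 | methyl arylacetate from 11 | COC(=O)Cc1cc(C2OCCO2)cc(OC)c1OCc1ccc(O[Si](C(C)C)(C(C)C)C(C)C)c(OC)c1 | intermediate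
13 | methyl aryldiazoacetate from 12 | COC(=O)C(=[N+]=[N-])c1cc(C2OCCO2)cc(OC)c1OCc1ccc(O[Si](C(C)C)(C(C)C)C(C)C)c(OC)c1 | intermediate
14 | methyl (2S,3R)-cis-5-(1,3-dioxolan-2-yl)-7-methoxy-2-Ar-2,3-dihydrobenzofuran-3-carboxylate | O1CCOC1c1cc(OC)c2c(c1)[C@@H](C(=O)OC)[C@@H](c1ccc(O[Si](C(C)C)(C(C)C)C(C)C)c(OC)c1)O2 | intermediate
15 | (2S,3S)-cis-3-(hydroxymethyl) analogue of 14 | O1CCOC1c1cc(OC)c2c(c1)[C@@H](CO)[C@@H](c1ccc(O[Si](C(C)C)(C(C)C)C(C)C)c(OC)c1)O2 | intermediate
16 | TIPS ether of 15 | O1CCOC1c1cc(OC)c2c(c1)[C@@H](CO[Si](C(C)C)(C(C)C)C(C)C)[C@@H](c1ccc(O[Si](C(C)C)(C(C)C)C(C)C)c(OC)c1)O2 | intermediate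
17 | (2S,3S)-cis-dihydrobenzofuran-5-carbaldehyde (ArB–CHO) | O=Cc1cc(OC)c2c(c1)[C@@H](CO[Si](C(C)C)(C(C)C)C(C)C)[C@@H](c1ccc(O[Si](C(C)C)(C(C)C)C(C)C)c(OC)c1)O2 | intermediate
18 | 2-lithio-2-[3-methoxy-4-(triisopropylsilyloxy)phenyl]-1,3-dithiane | COc1cc(C2([Li])SCCCS2)ccc1O[Si](C(C)C)(C(C)C)C(C)C | intermediate (not isolated)
19 | lithium enolate of (4S,5S)-4-(2-Ar-1,3-dithian-2-yl)-5-menthyloxydihydrofuran-2(3H)-one | COc1cc(C2(SCCCS2)[C@H]3C=C(O[Li])O[C@@H]3O[C@H]2C[C@@H](C)CC[C@@H]2C(C)C)ccc1O[Si](C(C)C)(C(C)C)C(C)C | intermediate (not isolated)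
20 | (3R,4S,5S)-3-[(S)-hydroxy(ArB)methyl]-4-(2-Ar-1,3-dithian-2-yl)-5-menthyloxydihydrofuran-2(3H)-one | COc1cc(C2(SCCCS2)[C@H]3[C@H]([C@H](O)c2cc(OC)c4c(c2)[C@@H](CO[Si](C(C)C)(C(C)C)C(C)C)[C@@H](c2ccc(O[Si](C(C)C)(C(C)C)C(C)C)c(OC)c2)O4)C(=O)O[C@@H]3O[C@H]2C[C@@H](C)CC[C@@H]2C(C)C)ccc1O[Si](C(C)C)(C(C)C)C(C)C | intermediate
21 | (2S,3S)-2-(2-Ar-1,3-dithian-2-yl)-3-[(S)-hydroxy(ArB)methyl]butane-1,4-diol | COc1cc(C2(SCCCS2)[C@H](CO)[C@H]([C@H](O)c2cc(OC)c3c(c2)[C@@H](CO[Si](C(C)C)(C(C)C)C(C)C)[C@@H](c2ccc(O[Si](C(C)C)(C(C)C)C(C)C)c(OC)c2)O3)CO)ccc1O[Si](C(C)C)(C(C)C)C(C)C | intermediate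
22 | (2S,3S)-3-(2-Ar-1,3-dithian-2-yl)-4-hydroxy-2-(hydroxymethyl)-1-ArB-butan-1-one | COc1cc(C2(SCCCS2)[C@H](CO)[C@H](C(=O)c2cc(OC)c3c(c2)[C@@H](CO[Si](C(C)C)(C(C)C)C(C)C)[C@@H](c2ccc(O[Si](C(C)C)(C(C)C)C(C)C)c(OC)c2)O3)CO)ccc1O[Si](C(C)C)(C(C)C)C(C)C | intermediate
23 | (2S,3S)-2,3-bis(hydroxymethyl)-1-Ar-4-ArB-butane-1,4-dione | COc1cc(C(=O)[C@H](CO)[C@H](C(=O)c2cc(OC)c3c(c2)[C@@H](CO[Si](C(C)C)(C(C)C)C(C)C)[C@@H](c2ccc(O[Si](C(C)C)(C(C)C)C(C)C)c(OC)c2)O3)CO)ccc1O[Si](C(C)C)(C(C)C)C(C)C | intermediate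
24 | tris-TIPS ether of the target, (7S,8S,7'S,8'S), both aryls endo | COc1cc([C@H]2OC[C@@H]3[C@H]2CO[C@@H]3c2cc(OC)c3c(c2)[C@@H](CO[Si](C(C)C)(C(C)C)C(C)C)[C@@H](c2ccc(O[Si](C(C)C)(C(C)C)C(C)C)c(OC)c2)O3)ccc1O[Si](C(C)C)(C(C)C)C(C)C | intermediate
25 | CNP0303197.1 | COc1cc([C@H]2OC[C@@H]3[C@H]2CO[C@@H]3c2cc(OC)c3c(c2)[C@@H](CO)[C@@H](c2ccc(O)c(OC)c2)O3)ccc1O | target

Total step count: 19.
Longest linear sequence: 16 steps (vanillin 5 through steps 3, 5, 6–19 to 25).

Steps most likely to fail

Step 14. The hindered lithium enolate may exchange a proton or sit unreacted before the bulky, electron-rich aldehyde is captured, so that only the conjugate adduct forms; some 1,2-addition of the carbanion to the lactone carbonyl is also possible. The fallback separates the two bond formations. It sets out from 7 and 4 and comes back at 20. The conjugate addition is run alone (n-BuLi, THF, −78 °C, then 4) and quenched with aqueous NH4Cl to give the isolated Michael adduct (4S,5S)-4-(2-Ar-1,3-dithian-2-yl)-5-[(1S,2R,5S)-menthyloxy]dihydrofuran-2(3H)-one F1. F1 is then enolised on its own with LiN(iPr)2 at −78 °C, the enolate is exchanged to zinc with ZnCl2, and 17 is added in a directed aldol addition, again anti to the C4 substituent, to give 20.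

Step 18. With two ketones, each α to a stereocentre and β to a hydroxyl, the double reduction may suffer from enolisation or dehydration before ring closure, from incomplete facial control at the first ring, or from acid-induced ionisation of a benzylic C–O bond that drifts an endo aryl to exo. The fallback builds the rings one at a time. It sets out from 22 and comes back at 24. The single γ-hydroxy ketone of 22 is reductively cyclised first (Et3SiH, BF3·OEt2, CH2Cl2, −78 °C) to the monocyclic (2S,3S,4S)-2-ArB-3-(hydroxymethyl)-4-(2-Ar-1,3-dithian-2-yl)tetrahydrofuran F2. The dithiane is then removed with PhI(O2CCF3)2 in buffered aqueous MeCN to give the ketone (2S,3S,4S)-4-(Ar-carbonyl)-2-ArB-3-(hydroxymethyl)tetrahydrofuran F3. A second Et3SiH/BF3·OEt2 reduction of its γ-hydroxy ketone closes the other ring, with hydride delivered to the convex face of the now bicyclic ion, and gives 24. No 1,4-diketone is ever present.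

Step 10. The extra ortho methoxy group and the acetal may perturb the carbene conformation, eroding enantio- or cis-selectivity, and carbonyl- or acetal-derived side reactions may consume carbene. The fallback replaces catalyst control by separation of diastereomers. It sets out from 15 of insufficient enantiomeric purity and comes back at 15. The alcohol is esterified with (S)-2-methoxy-2-phenylacetic acid (dicyclohexylcarbodiimide, 4-dimethylaminopyridine, CH2Cl2, 0 °C) to give the (S)-O-methylmandelate of (2S,3S)-15 F4 together with the ester of its enantiomer, the (S)-O-methylmandelate of (2R,3R)-15 F5. The two are separated by chromatography or crystallisation, and F4 is cleaved with LiAlH4 (THF, −78 → 0 °C) to return enantiopure 15.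

Further compounds
F1 | step 14 | (4S,5S)-4-(2-Ar-1,3-dithian-2-yl)-5-[(1S,2R,5S)-menthyloxy]dihydrofuran-2(3H)-one | COc1cc(C2(SCCCS2)[C@H]3CC(=O)O[C@@H]3O[C@H]2C[C@@H](C)CC[C@@H]2C(C)C)ccc1O[Si](C(C)C)(C(C)C)C(C)C
F2 | step 18 | (2S,3S,4S)-2-ArB-3-(hydroxymethyl)-4-(2-Ar-1,3-dithian-2-yl)tetrahydrofuran | COc1cc(C2(SCCCS2)[C@@H]3CO[C@H](c2cc(OC)c4c(c2)[C@@H](CO[Si](C(C)C)(C(C)C)C(C)C)[C@@H](c2ccc(O[Si](C(C)C)(C(C)C)C(C)C)c(OC)c2)O4)[C@@H]3CO)ccc1O[Si](C(C)C)(C(C)C)C(C)C
F3 | step 18 | (2S,3S,4S)-4-(Ar-carbonyl)-2-ArB-3-(hydroxymethyl)tetrahydrofuran | COc1cc(C(=O)[C@@H]3CO[C@H](c2cc(OC)c4c(c2)[C@@H](CO[Si](C(C)C)(C(C)C)C(C)C)[C@@H](c2ccc(O[Si](C(C)C)(C(C)C)C(C)C)c(OC)c2)O4)[C@@H]3CO)ccc1O[Si](C(C)C)(C(C)C)C(C)C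
F4 | step 10 | (S)-O-methylmandelate of (2S,3S)-15 | O1CCOC1c1cc(OC)c2c(c1)[C@@H](COC(=O)[C@@H](OC)c1ccccc1)[C@@H](c1ccc(O[Si](C(C)C)(C(C)C)C(C)C)c(OC)c1)O2
F5 | step 10 | (S)-O-methylmandelate of (2R,3R)-15 (unwanted diastereomer) | O1CCOC1c1cc(OC)c2c(c1)[C@H](COC(=O)[C@@H](OC)c1ccccc1)[C@H](c1ccc(O[Si](C(C)C)(C(C)C)C(C)C)c(OC)c1)O2
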